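A direct plan would follow the biogenesis: the epoxy polyene A1 would be cyclised with Cp2TiCl (trivalent titanium) to the decalin diol A2, the C3 and C18 functions would be adjusted, and the side chain would be completed from the diene ester A3. Its weakest steps would be:
(1) the radical bicyclisation, since C4 would arise from a planar radical and its configuration, like the alkene position, would rest on a small conformational preference;
(2) the thioacylation and tin hydride reduction that remove the C3 oxygen, since that oxygen would only start the cyclisation and, with three redox steps at C18, five steps would add nothing to the skeleton;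
(3) the final enantioselective diacetoxylation of diene A3, since an unprecedented reaction would have to set the remote C13 centre on the most precious material.

The new route cuts, in this order, C14–C15 and C13–O (chain end), C3–C4 (ring A), C11–C12 and C9–C11 (side chain), C1–C10 and C4–C5 (the two arms on ring B). Ring B is bought as 2-methylcyclohex-2-enone and made chiral by one reduction; ring A closes last, when the C18 ester enolate at C4 displaces an iodide at C3. The structure allows this because C4 is the α-carbon of the only ester, lies next to the ring-B methine C5 (whose hydrogen steers the enolate by allylic 1,3-strain), and C1–C3 are plain CH2 groups. Hence no oxygen ever sits on C3, C4 is set in a closed transition state and not from a planar radical, and C13 comes from a Sharpless epoxidation followed by a one-carbon homologation of a known type.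

Key step: step 10

Assumption: atoms carry labdane numbers (C4 quaternary with ester C18 and a methyl; C5/C10 ring fusion; C20 the methyl on C10; C8 with the exocyclic methylene C17; C9 with the chain C11–C16, carbinol C13, hydroxymethyl C16, vinyl C14=C15).
Remark: compounds 7–17 are carried as mixtures of epimers at the propanoate α-carbon (the future C4); this centre is set in step 10 and is left open in their SMILES. Compounds 1 and 4, (3-bromopropoxy)(tert-butyl)dimethylsilane and Eschenmoser's salt are taken as commercial.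

Step 1
Reactants: 1 2-[(trimethylsilyl)methyl]prop-2-en-1-yl acetate
Product: 3 tert-butyl(diphenyl)({2-[(trimethylsilyl)methyl]prop-2-en-1-yl}oxy)silane, via allylic alcohol 2 (not isolated)
Conditions: K2CO3 (0.1 equiv), MeOH, 0 °C; concentrate; then TBDPSCl, imidazole, CH2Cl2, 0 °C to rt
Reagents that add atoms: tert-butyl(chloro)diphenylsilane CC(C)(C)[Si](Cl)(c1ccccc1)c1ccccc1
Why: Methanolysis of the acetate and silyl ether formation at the primary hydroxyl should give a base-stable, oxygenated 2-substituted allylsilane; no stereocentre is involved.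

Step 2
Reactants: 4 2-methylcyclohex-2-en-1-one
Product: 5 (1R)-2-methylcyclohex-2-en-1-ol
Conditions: (S)-2-methyl-CBS-oxazaborolidine (10 mol %), BH3·SMe2 (0.7 equiv), THF, −20 °C; MeOH quench
Reagents that add atoms: none
Why: Corey–Bakshi–Shibata reduction, in which the methyl-substituted alkenyl arm acts as the large group, should give the (R)-allylic alcohol; this C9–O centre is the source of all ring stereocentres.

Step 3
Reactants: 5 (1R)-2-methylcyclohex-2-en-1-ol
Product: 7 methyl 2-[(1R)-2-methylcyclohex-2-en-1-yl]propanoate, via ketene acetal 6 (not isolated)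
Conditions: CH3CH2C(OMe)3 (5 equiv), propionic acid (5 mol %), xylene, 140 °C, methanol distilled off
Reagents that add atoms: trimethyl orthopropionate CCC(OC)(OC)OC
Why: Johnson orthoester Claisen rearrangement: the mixed ketene acetal should rearrange suprafacially, so the C9–O chirality passes to C5 (new C4–C5 bond on the face the oxygen leaves) and the alkene moves to C9=C10.

Step 4
Reactants: 7 methyl 2-[(1R)-2-methylcyclohex-2-en-1-yl]propanoate
Product: 8 methyl 2-[(1R)-2-methyl-4-oxocyclohex-2-en-1-yl]propanoate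
Conditions: Rh2(cap)4 [dirhodium tetrakis(caprolactamate)] (1 mol %), t-BuOOH (70% in water, 5 equiv), K2CO3 (0.5 equiv), CH2Cl2, rt
Reagents that add atoms: tert-butyl hydroperoxide CC(C)(C)OO
Why: Radical allylic C–H oxidation (peroxyl abstraction, mixed peroxide, collapse to ketone) at the ring CH2 next to the less substituted alkene carbon should give the β-methyl enone (C8 ketone) without touching C5.

Step 5
Reactants: 8 methyl 2-[(1R)-2-methyl-4-oxocyclohex-2-en-1-yl]propanoate
Product: 12 methyl 2-[(1R,2R)-2-{3-[tert-butyl(dimethyl)silyl]oxypropyl}-2-methyl-3-methylidene-4-oxocyclohexyl]propanoate, via silyl enol ether 9 (not isolated), via Mannich base 10 (not isolated), via ammonium iodide 11 (not isolated)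
Conditions: TBSO(CH2)3MgBr (1.5 equiv, from the bromide and Mg), CuBr·SMe2 (10 mol %), TMSCl, HMPA, THF, −78 to −40 °C; then Me2N=CH2 I (Eschenmoser's salt), CH2Cl2, rt, aq. NaHCO3; then MeI, THF, rt; then DBU, CH2Cl2, 0 °C
Reagents that add atoms: [3-(tert-butyldimethylsilyloxy)propyl]magnesium bromide CC(C)(C)[Si](C)(C)OCCC[Mg]Br; N,N-dimethylmethylideneammonium iodide (Eschenmoser's salt) C=[N+](C)C.[I-]
Why: Copper-catalysed, chlorosilane-accelerated conjugate addition should occur anti to the C5 substituent (held pseudoaxial by 1,2-allylic strain with the C10 methyl) and set the quaternary C10 with C1 trans to C4; the regiodefined enol ether is then aminomethylated at C9 (Mannich reaction), and quaternisation with β-elimination gives the α-methylene ketone that carries C11.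

Step 6
Reactants: 12 methyl 2-[(1R,2R)-2-{3-[tert-butyl(dimethyl)silyl]oxypropyl}-2-methyl-3-methylidene-4-oxocyclohexyl]propanoate; 3 tert-butyl(diphenyl)({2-[(trimethylsilyl)methyl]prop-2-en-1-yl}oxy)silane
Product: 14 methyl 2-[(1R,2R,3S)-2-{3-[tert-butyl(dimethyl)silyl]oxypropyl}-3-(3-{[tert-butyl(diphenyl)silyl]oxymethyl}but-3-en-1-yl)-2-methyl-4-oxocyclohexyl]propanoate, via silyl enol ether 13 (not isolated)
Conditions: 3 (1.5 equiv), Tf2NH (5 mol %), CH2Cl2, −78 °C; then K2CO3, MeOH, 0 °C
Reagents that add atoms: none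
Why: Hosomi–Sakurai conjugate allylation should join C11 to C12 at the unhindered exocyclic enone carbon, and methanolysis of the enol ether should protonate C9 axially, away from the axial C10 methyl (also the thermodynamic outcome), which places the side chain equatorial and cis to that methyl.

Step 7
Reactants: 14 methyl 2-[(1R,2R,3S)-2-{3-[tert-butyl(dimethyl)silyl]oxypropyl}-3-(3-{[tert-butyl(diphenyl)silyl]oxymethyl}but-3-en-1-yl)-2-methyl-4-oxocyclohexyl]propanoate
Product: 15 methyl 2-[(1R,2R,3R)-2-{3-[tert-butyl(dimethyl)silyl]oxypropyl}-3-(3-{[tert-butyl(diphenyl)silyl]oxymethyl}but-3-en-1-yl)-2-methyl-4-methylidenecyclohexyl]propanoate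
Conditions: Ph3PCH3Br (3 equiv), KOtBu (2.8 equiv), toluene, 0 to 80 °C
Reagents that add atoms: methyltriphenylphosphonium bromide C[P+](c1ccccc1)(c1ccccc1)c1ccccc1.[Br-]
Why: Wittig methylenation of the hindered C8 ketone should install C17; C9 is already in its more stable configuration (the descriptor changes only through priorities), and the ester and silyl ethers are inert to the ylide.

Step 8
Reactants: 15 methyl 2-[(1R,2R,3R)-2-{3-[tert-butyl(dimethyl)silyl]oxypropyl}-3-(3-{[tert-butyl(diphenyl)silyl]oxymethyl}but-3-en-1-yl)-2-methyl-4-methylidenecyclohexyl]propanoate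
Product: 16 methyl 2-[(1R,2R,3R)-3-(3-{[tert-butyl(diphenyl)silyl]oxymethyl}but-3-en-1-yl)-2-(3-hydroxypropyl)-2-methyl-4-methylidenecyclohexyl]propanoate
Conditions: PPTS (0.2 equiv), MeOH, rt
Reagents that add atoms: none
Why: Mild acid methanolysis should cleave the primary tert-butyldimethylsilyl ether much faster than the tert-butyldiphenylsilyl ether and is too weak to isomerise the 1,1-disubstituted alkenes.

Step 9
Reactants: 16 methyl 2-[(1R,2R,3R)-3-(3-{[tert-butyl(diphenyl)silyl]oxymethyl}but-3-en-1-yl)-2-(3-hydroxypropyl)-2-methyl-4-methylidenecyclohexyl]propanoate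
Product: 17 methyl 2-[(1R,2R,3R)-3-(3-{[tert-butyl(diphenyl)silyl]oxymethyl}but-3-en-1-yl)-2-(3-iodopropyl)-2-methyl-4-methylidenecyclohexyl]propanoate
Conditions: I2, PPh3, imidazole, CH2Cl2, 0 °C
Reagents that add atoms: iodine II
Why: Appel-type iodination (alkoxyphosphonium salt, SN2 by iodide) should convert the primary alcohol at C3 into the iodide under neutral conditions.

Step 10
Reactants: 17 methyl 2-[(1R,2R,3R)-3-(3-{[tert-butyl(diphenyl)silyl]oxymethyl}but-3-en-1-yl)-2-(3-iodopropyl)-2-methyl-4-methylidenecyclohexyl]propanoate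
Product: 18 methyl (1S,4aS,5R,8aS)-5-(3-{[tert-butyl(diphenyl)silyl]oxymethyl}but-3-en-1-yl)-1,4a-dimethyl-6-methylidenedecahydronaphthalene-1-carboxylate
Conditions: LDA (1.3 equiv), THF, −78 °C; then DMPU, −78 to 0 °C (0.02 M)
Reagents that add atoms: none
Why: LDA should deprotonate C4, the only C–H acid left, and the lithium ester enolate should displace the primary iodide at C3 in an intramolecular SN2 alkylation; the closest known reaction type is ester-enolate cycloalkylation to cyclohexanecarboxylates with a quaternary α-carbon. Ring A closes 6-exo-tet through a chair, and because C1 (on C10) and C4 (on C5) are the trans-diequatorial arms of ring B, the ring fusion is trans by construction. The new stereocentre C4 is controlled by allylic 1,3-strain: the enolate unit C(OMe)OLi lies in the plane of C5–H and so ends equatorial as the C18 ester, anti to the C10 methyl, while the C4 methyl takes the axial site. The alternative transition state would put the enolate oxygens between C6 and the quaternary C10 and, in addition, syn-axial to the C10 methyl. The step needs selective enolisation and C-alkylation; the ketone is already methylenated, the alcohol is silylated, and ester enolates alkylate at carbon.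

Step 11
Reactants: 18 methyl (1S,4aS,5R,8aS)-5-(3-{[tert-butyl(diphenyl)silyl]oxymethyl}but-3-en-1-yl)-1,4a-dimethyl-6-methylidenedecahydronaphthalene-1-carboxylate
Product: 19 methyl (1S,4aS,5R,8aS)-5-[3-(hydroxymethyl)but-3-en-1-yl]-1,4a-dimethyl-6-methylidenedecahydronaphthalene-1-carboxylate
Conditions: TBAF, THF, 0 °C to rt
Reagents that add atoms: none
Why: Fluoride desilylation should free the 2-substituted allylic alcohol needed to direct the epoxidation; the hindered tertiary ester is inert.

Step 12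
Reactants: 19 methyl (1S,4aS,5R,8aS)-5-[3-(hydroxymethyl)but-3-en-1-yl]-1,4a-dimethyl-6-methylidenedecahydronaphthalene-1-carboxylate
Product: 20 methyl (1S,4aS,5R,8aS)-5-{2-[(2S)-2-(hydroxymethyl)oxiran-2-yl]ethyl}-1,4a-dimethyl-6-methylidenedecahydronaphthalene-1-carboxylate
Conditions: Ti(OiPr)4 (10 mol %), L-(+)-diisopropyl tartrate (12 mol %), t-BuOOH (2 equiv, in decane), 4 Å sieves, CH2Cl2, −20 °C
Reagents that add atoms: tert-butyl hydroperoxide CC(C)(C)OO
Why: Sharpless asymmetric epoxidation should touch only the alkene of the allylic alcohol (the C8=C17 alkene does not bind titanium), and L-(+)-tartrate should give the (2S)-epoxide under reagent control, forming the C13–O bond of the target.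

Step 13
Reactants: 20 methyl (1S,4aS,5R,8aS)-5-{2-[(2S)-2-(hydroxymethyl)oxiran-2-yl]ethyl}-1,4a-dimethyl-6-methylidenedecahydronaphthalene-1-carboxylate
Product: 21 methyl (1S,4aS,5R,8aS)-5-[(3R)-3-hydroxy-3-(hydroxymethyl)pent-4-en-1-yl]-1,4a-dimethyl-6-methylidenedecahydronaphthalene-1-carboxylate
Conditions: Me3S I (4 equiv), n-BuLi (3.8 equiv), THF, −10 °C to rt
Reagents that add atoms: trimethylsulfonium iodide C[S+](C)C.[I-]
Why: One-carbon homologation of a terminal epoxide to an allylic alcohol: dimethylsulfonium methylide should open the epoxide at its CH2 carbon (C14) and a second equivalent should induce β-elimination of dimethyl sulfide to form C14=C15; the C13–O bond is never broken, so the (2S)-epoxide gives the (3R)-diol, and the Payne rearrangement of this 2,2-disubstituted epoxy alkoxide is degenerate.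

Compound list
1 | 2-[(trimethylsilyl)methyl]prop-2-en-1-yl acetate | CC(=O)OCC(=C)C[Si](C)(C)C | starting material
2 | 2-[(trimethylsilyl)methyl]prop-2-en-1-ol | OCC(=C)C[Si](C)(C)C | intermediate
3 | tert-butyl(diphenyl)({2-[(trimethylsilyl)methyl]prop-2-en-1-yl}oxy)silane | C[Si](C)(C)CC(=C)CO[Si](c1ccccc1)(c1ccccc1)C(C)(C)C | intermediate
4 | 2-methylcyclohex-2-en-1-one | CC1=CCCCC1=O | starting material
5 | (1R)-2-methylcyclohex-2-en-1-ol | CC1=CCCC[C@H]1O | intermediate
6 | (6R)-6-[(1-methoxyprop-1-en-1-yl)oxy]-1-methylcyclohex-1-ene (alkene geometry open) | CC=C(OC)O[C@@H]1CCCC=C1C | intermediate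
7 | methyl 2-[(1R)-2-methylcyclohex-2-en-1-yl]propanoate | COC(=O)C(C)[C@H]1CCCC=C1C | intermediate
8 | methyl 2-[(1R)-2-methyl-4-oxocyclohex-2-en-1-yl]propanoate | COC(=O)C(C)[C@H]1CCC(=O)C=C1C | intermediate
9 | methyl 2-[(1R,2R)-2-{3-[tert-butyl(dimethyl)silyl]oxypropyl}-2-methyl-4-[(trimethylsilyl)oxy]cyclohex-3-en-1-yl]propanoate | COC(=O)C(C)[C@H]1CCC(O[Si](C)(C)C)=C[C@]1(C)CCCO[Si](C)(C)C(C)(C)C | intermediate
10 | methyl 2-[(1R,2R)-2-{3-[tert-butyl(dimethyl)silyl]oxypropyl}-3-[(dimethylamino)methyl]-2-methyl-4-oxocyclohexyl]propanoate (ring C3 epimers) | COC(=O)C(C)[C@H]1CCC(=O)C(CN(C)C)[C@]1(C)CCCO[Si](C)(C)C(C)(C)C | intermediate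
11 | {[(2R,3R)-2-{3-[tert-butyl(dimethyl)silyl]oxypropyl}-3-(1-methoxy-1-oxopropan-2-yl)-2-methyl-6-oxocyclohexyl]methyl}trimethylammonium iodide | COC(=O)C(C)[C@H]1CCC(=O)C(C[N+](C)(C)C)[C@]1(C)CCCO[Si](C)(C)C(C)(C)C.[I-] | intermediate
12 | methyl 2-[(1R,2R)-2-{3-[tert-butyl(dimethyl)silyl]oxypropyl}-2-methyl-3-methylidene-4-oxocyclohexyl]propanoate | COC(=O)C(C)[C@H]1CCC(=O)C(=C)[C@]1(C)CCCO[Si](C)(C)C(C)(C)C | intermediate
13 | methyl 2-[(1R,2R)-2-{3-[tert-butyl(dimethyl)silyl]oxypropyl}-3-(3-{[tert-butyl(diphenyl)silyl]oxymethyl}but-3-en-1-yl)-2-methyl-4-[(trimethylsilyl)oxy]cyclohex-3-en-1-yl]propanoate | COC(=O)C(C)[C@H]1CCC(O[Si](C)(C)C)=C(CCC(=C)CO[Si](c2ccccc2)(c2ccccc2)C(C)(C)C)[C@]1(C)CCCO[Si](C)(C)C(C)(C)C | intermediate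
14 | methyl 2-[(1R,2R,3S)-2-{3-[tert-butyl(dimethyl)silyl]oxypropyl}-3-(3-{[tert-butyl(diphenyl)silyl]oxymethyl}but-3-en-1-yl)-2-methyl-4-oxocyclohexyl]propanoate (two chains trans, side chain cis to the ring methyl) | COC(=O)C(C)[C@H]1CCC(=O)[C@@H](CCC(=C)CO[Si](c2ccccc2)(c2ccccc2)C(C)(C)C)[C@]1(C)CCCO[Si](C)(C)C(C)(C)C | intermediate
15 | methyl 2-[(1R,2R,3R)-2-{3-[tert-butyl(dimethyl)silyl]oxypropyl}-3-(3-{[tert-butyl(diphenyl)silyl]oxymethyl}but-3-en-1-yl)-2-methyl-4-methylidenecyclohexyl]propanoate | COC(=O)C(C)[C@H]1CCC(=C)[C@@H](CCC(=C)CO[Si](c2ccccc2)(c2ccccc2)C(C)(C)C)[C@]1(C)CCCO[Si](C)(C)C(C)(C)C | intermediate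
16 | methyl 2-[(1R,2R,3R)-3-(3-{[tert-butyl(diphenyl)silyl]oxymethyl}but-3-en-1-yl)-2-(3-hydroxypropyl)-2-methyl-4-methylidenecyclohexyl]propanoate | COC(=O)C(C)[C@H]1CCC(=C)[C@@H](CCC(=C)CO[Si](c2ccccc2)(c2ccccc2)C(C)(C)C)[C@]1(C)CCCO | intermediate
17 | methyl 2-[(1R,2R,3R)-3-(3-{[tert-butyl(diphenyl)silyl]oxymethyl}but-3-en-1-yl)-2-(3-iodopropyl)-2-methyl-4-methylidenecyclohexyl]propanoate | COC(=O)C(C)[C@H]1CCC(=C)[C@@H](CCC(=C)CO[Si](c2ccccc2)(c2ccccc2)C(C)(C)C)[C@]1(C)CCCI | intermediate
18 | methyl (1S,4aS,5R,8aS)-5-(3-{[tert-butyl(diphenyl)silyl]oxymethyl}but-3-en-1-yl)-1,4a-dimethyl-6-methylidenedecahydronaphthalene-1-carboxylate | CC(C)(C)[Si](OCC(=C)CC[C@@H]1C(=C)CC[C@H]2[C@@]1(C)CCC[C@]2(C)C(=O)OC)(c3ccccc3)c4ccccc4 | intermediate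
19 | methyl (1S,4aS,5R,8aS)-5-[3-(hydroxymethyl)but-3-en-1-yl]-1,4a-dimethyl-6-methylidenedecahydronaphthalene-1-carboxylate | OCC(=C)CC[C@@H]1C(=C)CC[C@H]2[C@@]1(C)CCC[C@]2(C)C(=O)OC | intermediate
20 | methyl (1S,4aS,5R,8aS)-5-{2-[(2S)-2-(hydroxymethyl)oxiran-2-yl]ethyl}-1,4a-dimethyl-6-methylidenedecahydronaphthalene-1-carboxylate | OC[C@@]1(CC[C@@H]2C(=C)CC[C@H]3[C@@]2(C)CCC[C@]3(C)C(=O)OC)CO1 | intermediate
21 | methyl (1S,4aS,5R,8aS)-5-[(3R)-3-hydroxy-3-(hydroxymethyl)pent-4-en-1-yl]-1,4a-dimethyl-6-methylidenedecahydronaphthalene-1-carboxylate | C=C[C@@](O)(CO)CC[C@@H]1C(=C)CC[C@H]2[C@@]1(C)CCC[C@]2(C)C(=O)OC | target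

Total step count: 13. Longest linear sequence: 12 steps (steps 2–13, from 4 to 21).

Steps most likely to fail:

Step 4. Hydrogen abstraction may also take place at the tertiary allylic C5–H, which would lead to the transposed enone and to peroxides. The fallback sets out from 7 and comes back at 8 without any C–H abstraction. The alkene is epoxidised with m-CPBA to methyl 2-[(2R)-1-methyl-7-oxabicyclo[4.1.0]heptan-2-yl]propanoate F1. The epoxide is opened at its secondary carbon with sodium phenylselenide (PhSeSePh, NaBH4, EtOH) to methyl 2-[(1R)-2-hydroxy-2-methyl-3-(phenylselanyl)cyclohexyl]propanoate F2. Oxidation with H2O2 and selenoxide elimination away from the carbinol give methyl 2-[(1R)-2-hydroxy-2-methylcyclohex-3-en-1-yl]propanoate F3, and oxidative 1,3-transposition with pyridinium chlorochromate gives 8.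

Step 5. Capture of the hindered silyl enol ether by the iminium salt may be slow, and the α-methylene ketone 12 may dimerise before it is used. The fallback sets out from 8 and comes back at 15 without passing through 12. But-3-ene-1,2-diol is silylated at the primary hydroxyl (TBDPSCl, imidazole) to 1-{[tert-butyl(diphenyl)silyl]oxy}but-3-en-2-ol F4 and oxidised with Dess–Martin periodinane to 1-{[tert-butyl(diphenyl)silyl]oxy}but-3-en-2-one F5. The silyl enol ether 9, made from 8 as in step 5, adds to F5 in a Mukaiyama–Michael reaction (Tf2NH cat.) to give the diketone methyl 2-[(1R,2R)-2-{3-[tert-butyl(dimethyl)silyl]oxypropyl}-3-(4-{[tert-butyl(diphenyl)silyl]oxy}-3-oxobutyl)-2-methyl-4-oxocyclohexyl]propanoate F6. Equilibration of C9 with NaOMe in MeOH and double Wittig methylenation then give 15. This variant relies on thermodynamic control at C9, which is weaker than the protonation used in step 6.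

Step 13. The alkoxides next to the sulfonium centre may close a cyclic ether instead of undergoing elimination. The fallback sets out from 19 and comes back at 21. Compound 19 is epoxidised with D-(−)-diisopropyl tartrate in place of the L-ester to methyl (1S,4aS,5R,8aS)-5-{2-[(2R)-2-(hydroxymethyl)oxiran-2-yl]ethyl}-1,4a-dimethyl-6-methylidenedecahydronaphthalene-1-carboxylate F7. Parikh–Doering oxidation (SO3·pyridine, DMSO, Et3N) gives methyl (1S,4aS,5R,8aS)-5-{2-[(2S)-2-formyloxiran-2-yl]ethyl}-1,4a-dimethyl-6-methylidenedecahydronaphthalene-1-carboxylate F8, and Wittig methylenation gives methyl (1S,4aS,5R,8aS)-5-{2-[(2R)-2-ethenyloxiran-2-yl]ethyl}-1,4a-dimethyl-6-methylidenedecahydronaphthalene-1-carboxylate F9. Opening of the epoxide at its CH2 carbon with aqueous NaOH in DMSO gives 21. Because the vinyl group here grows from the former hydroxymethyl carbon, the antipodal tartrate leads to the same (3R)-diol.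

Further compounds
F1 | step 4 | methyl 2-[(2R)-1-methyl-7-oxabicyclo[4.1.0]heptan-2-yl]propanoate | COC(=O)C(C)[C@H]1CCCC2OC12C
F2 | step 4 | methyl 2-[(1R)-2-hydroxy-2-methyl-3-(phenylselanyl)cyclohexyl]propanoate | COC(=O)C(C)[C@H]1CCCC([Se]c2ccccc2)C1(C)O
F3 | step 4 | methyl 2-[(1R)-2-hydroxy-2-methylcyclohex-3-en-1-yl]propanoate | COC(=O)C(C)[C@H]1CCC=CC1(C)O
F4 | step 5 | 1-{[tert-butyl(diphenyl)silyl]oxy}but-3-en-2-ol | C=CC(O)CO[Si](c1ccccc1)(c1ccccc1)C(C)(C)C
F5 | step 5 | 1-{[tert-butyl(diphenyl)silyl]oxy}but-3-en-2-one | C=CC(=O)CO[Si](c1ccccc1)(c1ccccc1)C(C)(C)C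
F6 | step 5 | methyl 2-[(1R,2R)-2-{3-[tert-butyl(dimethyl)silyl]oxypropyl}-3-(4-{[tert-butyl(diphenyl)silyl]oxy}-3-oxobutyl)-2-methyl-4-oxocyclohexyl]propanoate | COC(=O)C(C)[C@H]1CCC(=O)C(CCC(=O)CO[Si](c2ccccc2)(c2ccccc2)C(C)(C)C)[C@]1(C)CCCO[Si](C)(C)C(C)(C)C
F7 | step 13 | methyl (1S,4aS,5R,8aS)-5-{2-[(2R)-2-(hydroxymethyl)oxiran-2-yl]ethyl}-1,4a-dimethyl-6-methylidenedecahydronaphthalene-1-carboxylate | OC[C@]1(CC[C@@H]2C(=C)CC[C@H]3[C@@]2(C)CCC[C@]3(C)C(=O)OC)CO1
F8 | step 13 | methyl (1S,4aS,5R,8aS)-5-{2-[(2S)-2-formyloxiran-2-yl]ethyl}-1,4a-dimethyl-6-methylidenedecahydronaphthalene-1-carboxylate | O=C[C@]1(CC[C@@H]2C(=C)CC[C@H]3[C@@]2(C)CCC[C@]3(C)C(=O)OC)CO1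
F9 | step 13 | methyl (1S,4aS,5R,8aS)-5-{2-[(2R)-2-ethenyloxiran-2-yl]ethyl}-1,4a-dimethyl-6-methylidenedecahydronaphthalene-1-carboxylate | C=C[C@]1(CC[C@@H]2C(=C)CC[C@H]3[C@@]2(C)CCC[C@]3(C)C(=O)OC)CO1
A1 | direct plan | (5E,9E)-12-[(2R,3R)-3-(hydroxymethyl)-3-methyloxiran-2-yl]-6,10-dimethyldodeca-5,9-dien-2-one | CC(=O)CC/C=C(\C)CC/C=C(\C)CC[C@H]1O[C@]1(C)CO
A2 | direct plan | 4-[(1R,4aS,5S,6R,8aS)-6-hydroxy-5-(hydroxymethyl)-5,8a-dimethyl-2-methylidenedecahydronaphthalen-1-yl]butan-2-one | CC(=O)CC[C@@H]1C(=C)CC[C@H]2[C@@]1(C)CC[C@@H](O)[C@]2(C)CO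
A3 | direct plan | methyl (1S,4aS,5R,8aS)-1,4a-dimethyl-6-methylidene-5-(3-methylidenepent-4-en-1-yl)decahydronaphthalene-1-carboxylate | C=CC(=C)CC[C@@H]1C(=C)CC[C@H]2[C@@]1(C)CCC[C@]2(C)C(=O)OC
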